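Start from the leftover: the last 3 readings of the epsilon run average s = 42.7 % target, so 57.3 % of the substrate charged stands elsewhere while the curve lies flat. The proposed steps include intermediate C ⇌ target, so take that flat stretch as this equilibrium, with target holding the fraction s of a common pool.

| flask | substrate | reagent | capture agent | remark | time |
|---|---|---|---|---|---|
| epsilon | 0.10 M | 4 equiv | 0.31 mM | run made earlier |  |
| theta | 0.10 M | 4 equiv | 4.7 mM | run made earlier |  |
| oak | 0.10 M | 4.00 equiv | 0.250 mM |  | 4.0 d |
| ash | 0.10 M | 4.00 equiv | 0.500 mM |  | 4.0 d |
| alder | 0.10 M | 4.00 equiv | 1.00 mM |  | 4.0 d |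
| maple | 0.10 M | 4.00 equiv | 2.00 mM |  | 4.0 d |
| elm | 0.10 M | 4.00 equiv | 4.00 mM |  | 4.0 d |

| epsilon: time / h | epsilon: target / % | theta: time / h | theta: target / % |
|---|---|---|---|
| 8.00 | 18 | 8.00 | 23 |
| 15.0 | 33 | 15.0 | 31 |
| 25.0 | 39 | 25.0 | 37 |
| 30.0 | 44 | 30.0 | 39 |
| 40.0 | 45 | 40.0 | 40 |
| 50.0 | 39 | 50.0 | 39 |

(readings scatter by 1.5 percentage points)

- the earlier runs were read with a standard deviation of 1.5 percentage points
- what may be going on: reagent + intermediate A <-> intermediate B; intermediate C <-> target; substrate + reagent -> intermediate C; capture agent + intermediate C -> trapped intermediate; substrate + reagent -> intermediate A; 2 reagent -> homo dimer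
- "hardly changes" means that all values lie within two and a half points (for a concentration: within two and a half percent of the largest)

- amount of target at the end, in percent of the substrate charged for oak, ash, alder, maple, elm, in this order
- how the row runs (rises, then falls / hardly changes / falls, then rises / falls all the way / rises all the way)

Now your own reckoning. Assume each capture agent traps one intermediate C and that the whole charge c_T is used, making it the limiting reagent of that step. It then takes c_T/c_A of the pool, where c_A is the substrate charge. The pool splits again, and target bears the fraction s of that loss. Fold this into the span D = s(c_T,elm − c_T,oak)/c_A = 1.6 percentage points, the points of target lost from oak to elm. That lies inside the band for "hardly changes", so expect a row near 42.7 % that hardly changes. Replacing the late curve by its mean costs little: leaving out the low last reading gives 1.7 points.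

Is one number enough? Between epsilon and theta the same span gives 1.9 points, while the means of their last 3 readings differ by 3.3 points, a gap read with a scatter of 1.2 points. The two stand 1.5 points apart, close to that scatter, so the number survives, narrowly.

The forecast differs, running from 42.2 % at oak to 38.8 % at elm, so falls all the way: it sets target at a plateau “minus the capture agent charged, as a percentage of substrate”, where your reckoning takes off target's share s of that charge.

The flasks give 43.6 %, 43.5 %, 43.2 %, 42.8 % and 41.9 %: the row hardly changes.

    reagent + intermediate A ⇌ intermediate B (K = 6.50 M⁻¹, k = 0.156 M⁻¹ h⁻¹)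
    intermediate C ⇌ target (K = 0.835, k = 0.0595 h⁻¹)
    substrate + reagent → intermediate C (k = 1.03 M⁻¹ h⁻¹)
    capture agent + intermediate C → trapped intermediate (k = 3.95 M⁻¹ h⁻¹)
    substrate + reagent → intermediate A (k = 0.0423 M⁻¹ h⁻¹)
    2 reagent → homo dimer (k = 0.110 M⁻¹ h⁻¹)

From oak to elm target falls 1.7 points, against D of 1.6 points. Maple, reckoned the same way at 0.75 points, ends 0.8 points below oak. Elm holds 4.00 % trapped intermediate with capture agent at 0 %, as assumed. The row takes this shape because target runs back to intermediate C: with that backward run taken away, target in elm stands at 91.6 % instead of 41.9 %.

The readings were generated by integration from invented constants, noise included.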